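## Structural features

The target, C20H33BrO2, is a bridged tetracycle in which a norbornane (bridgeheads C6 and C13, one-carbon bridge C7, two-carbon bridges C4–C5 and C14–C15) shares the C7–C13 bond with a trans-decalin made of ring B (C7, C8, C9, C11, C12, C13) and ring A (C8, C9, C17, C19, C20, C21); atoms are numbered in the order of the SMILES string, with Br as atom 18. Nine stereocentres are present: C6, C7, C8, C9 and C17 are contiguous, C9 and C13 are quaternary, and C21 carries an axial hydroxyl syn to the axial C9 methyl. The isopropyl group on C4 and the hydroxyl on C15 are both exo, and C8 sits on C7 syn to the C14–C15 bridge. The norbornane allows ring B a single chair (C7–H and C14 axial), and in that chair the axial site of C8, occupied by hydrogen in the target, points straight at the exo oxygen on C15. The fragile groups are the secondary bromide (equatorial, next to quaternary C9, and γ to C21, so that a C20 or C8 enolate can displace it), the exo-norbornanol (Wagner–Meerwein shifts in acid) and the tertiary carbinol. The real difficulty is the C8/C9 pair with the adjoining equatorial bromide and its relation to the norbornane. The key step exploits two features: Br on C17, the methyl-bearing C9 and the oxygenated C21 are the imprint of a bromonium ion opened across the ten-membered ring C7–C8–C21–C20–C19–C17=C9–C11–C12–C13 by the enol carbon C8, and an angular carboxyl carbon on C8 lies within bonding distance of O15, so the two can be tied together as a lactone.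

## Logic of the disconnections

**34 ⇒ 33.** The C21–CH3 bond is cut. Removing it leaves a ketone, which is the natural end point of an enol-terminated cyclisation. The forward step must add methyl from the equatorial side of C21 (axial OH, syn to the C9 methyl) without enolising towards C20, which could expel the bromide.

**33 ⇒ 31.** C8–H and O15–H are replaced by one carbonyl carbon bonded to both C8 and O15. In the only chair of ring B, an angular ester carbon on C8 and an exo OR group on C15 would have to occupy the same space, and an exo C15 alkoxide beside a C8 ester would lactonise anyway. The δ-lactone turns this clash into a bond and removes two protecting-group operations. The forward step needs acyl–oxygen cleavage and decarboxylation without breaking C8–C21, and protonation of C8 trans to the C9 methyl.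

**31 ⇒ 30.** C8–C9 and C17–Br are cut. One C–C bond turns the tetracyclic decalin problem into a ten-membered ring on the norbornane, and three stereocentres (C8, C9, C17) come from an E alkene and an enol. The forward step needs C- over O-capture and the trans-fused chair–chair mode.

**30 ⇒ 29 ⇒ 28.** A phenylsulfonyl group is added to C12, then C11–C12 is cut. The sulfone makes C12, which is neopentyl, nucleophilic, and the allylic chloride at C11 is the matching electrophile. The forward ring closure needs high dilution and a β-keto lactone that stays out of the way as its enolate.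

**28 ⇒ 27 + 7.** C8–C21 is cut, which separates the norbornane lactone from the six-carbon side chain. The forward step is a Claisen-type acylation of the lactone enolate and must not disturb the allylic chloride or the sulfone.

**7 ⇒ 6 ⇒ 5 ⇒ 4 ⇒ 1 + 2.** The chloride and amide are traced to the E allylic alcohol of an ester, and C19–C20 is cut by a [3,3] shift. The E geometry of C9=C17 must come from selective oxidation of the methyl group trans to the chain.

**27 ⇒ 25.** The lactone C–O bond is cut and C15 is returned to the ketone level. The hydride must enter from the endo face so that the alkoxide is exo and can reach the ester.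

**25 ⇒ 24.** C5–C6 is cut, which opens the norbornane to a cyclopentanone with a C5 sulfonate. Only the C6 enolate can close, and the tether fixes C6.

**24 ⇒ 22.** C7–C8 is cut, giving a 4,4-disubstituted cyclopentenone. The two-carbon unit must add to C7 anti to the branched C4 chain.

**22 ⇒ 21 ⇒ 20 ⇒ 19 ⇒ 18.** The C15 carbonyl, the tosylate, the sulfone oxidation level and the alcohol are removed in turn, back to a cyclopentenyl carboxylic acid. The order is set by the need to oxidise sulfur before a leaving group sits on C5.

**18 ⇒ 15 ⇒ 13 + 14.** C4–C13 is cut by an ester enolate [3,3] shift. Both new centres derive from one carbinol centre and the ketene acetal geometry, which the forward step must control.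

**13 ⇒ 12 ⇒ 8 + 9.** The carbinol is traced to the enone, and C12–C13 is cut to a vinylogous ester and lithiated thioanisole. The reduction must be enantioselective.

## Other disconnections considered

**Alternative 1:** The cut removes C7–C13, C14–C15 and C6–C15 (ring B and a cyclopentenone). It leaves enyne A1, in which ring A already carries the bromide, the C9 methyl and a ketal at C21. Forward, Co2(CO)8 complexes the C6≡C7 alkyne, and an amine N-oxide promotes the Pauson–Khand reaction with the 1,1-disubstituted C13=C14 alkene to give tricyclic enone A2.
- In its favour: three C–C bonds, ring B, quaternary C13 and the C15 carbonyl arise in one step of a well-established reaction type. No medium ring is needed, and ring A with its bromide can come from an ordinary bromonium polyene cyclisation.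
- Against it: a 1,7-enyne with a 1,1-disubstituted alkene is a slow substrate. The configuration of C13 relative to C8 and C9 rests on substrate control that is not obvious. A secondary bromide must survive low-valent cobalt. The norbornane is still open, so C5–C6, the C7–H centre and the exo alcohol remain to be made, and C4 must be set in an acyclic fragment.
- Comparison: on mechanism the alternative is the better, because its key step belongs to an established class and the chosen one is new. On structure the chosen plan is better, since the lactone and the ring B chair fix C8 and anti addition fixes C17, whereas A2 leaves three norbornane centres open. On step economy the two are about equal.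

**Alternative 2:** The cut removes C6–C15 and C4–C5, both rings of the norbornanone. It leads back to decalin selenoester A3, with a vinyl group on C7 and a 2-methylprop-1-enyl group on C13. Forward, Bu3SnH and an initiator give the C15 acyl radical, which closes 5-exo on C6; the C5 radical then closes 5-exo on C4, and hydrogen transfer to the tertiary radical gives ketone A4.
- In its favour: two rings, the C15 carbonyl and the isopropyl group appear together. The decalin with the C21 carbinol is made first by conventional chemistry. The C15 ketone would be reduced from the endo face exactly as in the chosen route, an equal point.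
- Against it: the second closure must form a strained bicyclo[2.2.1] ring from a primary radical onto a trisubstituted alkene and competes with simple reduction. The exo position of the isopropyl group is under kinetic control only. Tin hydride forbids a bromide, so C17 is a ketal, and the equatorial bromide next to quaternary C9 would have to come from an axial alcohol by inversion at a neopentyl-like centre, which is likely to fail or rearrange.
- Comparison: on structure the alternative is equal or better for the norbornane (no medium ring, C6 and C13 tied by the tether) but clearly worse for the C17 bromide, which the chosen step installs with its configuration. On mechanism a radical cascade of a known type is a point for the alternative. On step economy it is similar before the key step and worse after it.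

**Alternative 3:** The cut is C5–C6 alone. The precursor is cyclopentene tosylate A5, which already holds rings A and B. Forward, buffered formolysis ionises C5–OTs with participation of the C6=C15 alkene, and formate captures the bridged cation on the exo face to give A6.
- In its favour: the exo C15–O bond is formed with the right configuration by the reaction itself. This is the equal of the hydride reduction in the chosen route and saves a step afterwards. The reaction class is long established, and bromide and ketone are already in place.
- Against it: the bridged ion is symmetric about C6 and C15 only in the parent system. Here formate can open it at C15 (wanted) or at C6 (a constitutional isomer), and hydride shifts can spread the charge. The bromide and ketone must survive warm formic acid. The decalin with C8, C9 and C17 must be solved separately.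
- Comparison: on structure it is better for the C15 oxygen and worse for regiocontrol of the norbornane. On mechanism it is established cation chemistry, but with less internal control than the tethered chosen step. On step economy it is shorter after the key step but not shorter overall.

Key step: step 19

Assumption: joining O15 and the C8 carboxyl carbon as a δ-lactone (in place of a separate silyl ether and alkyl ester) is treated as a change of protecting groups; the carbon skeletons of 30 and 31 and the bond formed in the key step are unchanged.

Remark: C8 in 28, 29 and 30 is an epimerisable, enolisable centre and is written without configuration; C12 in 29 is a mixture that is erased in step 18.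

## Steps

Step 1
Reactants: 1 2-methylbut-3-en-2-ol; 2 triethyl orthoacetate
Product: 4 ethyl 5-methylhex-4-enoate, via mixed ketene acetal 3 (not isolated)
Conditions: EtCO2H (cat.), neat, 140 °C, EtOH distilled off
Reagents that add atoms: none
Why: Johnson–Claisen rearrangement: acid-catalysed exchange gives the allyl ketene acetal 3, which undergoes a [3,3] shift on heating. No stereocentre is formed; the product carries C21 (ester), C20, C19, C17=C9 and both C9 methyl groups.

Step 2
Reactants: 4 ethyl 5-methylhex-4-enoate
Product: 5 ethyl (E)-6-hydroxy-5-methylhex-4-enoate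
Conditions: SeO2 (cat.), t-BuOOH, salicylic acid (cat.), CH2Cl2, rt
Reagents that add atoms: tert-butyl hydroperoxide CC(C)(C)OO
Why: SeO2 allylic oxidation (ene reaction, then [2,3] shift) attacks the methyl group trans to the chain of a trisubstituted alkene, so C11 is hydroxylated and the E geometry needed for C9=C17 is fixed. Catalytic SeO2 with the hydroperoxide limits over-oxidation to the enal.

Step 3
Reactants: 5 ethyl (E)-6-hydroxy-5-methylhex-4-enoate
Product: 6 (E)-6-hydroxy-N-methoxy-N,5-dimethylhex-4-enamide
Conditions: MeNH(OMe)·HCl, i-PrMgCl (excess), THF, −20 to 0 °C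
Reagents that add atoms: N,O-dimethylhydroxylamine hydrochloride CNOC.Cl
Why: Weinreb amide formation by direct aminolysis of the ethyl ester with the chloromagnesium amide; the allylic alcohol is carried as its magnesium alkoxide.

Step 4
Reactants: 6 (E)-6-hydroxy-N-methoxy-N,5-dimethylhex-4-enamide
Product: 7 (E)-6-chloro-N-methoxy-N,5-dimethylhex-4-enamide
Conditions: PPh3, hexachloroacetone, CH2Cl2, −20 to 0 °C
Reagents that add atoms: hexachloroacetone O=C(C(Cl)(Cl)Cl)C(Cl)(Cl)Cl
Why: Appel-type chlorination of a primary allylic alcohol through the alkoxyphosphonium salt; SN2 at C11 occurs without allylic shift or loss of the E geometry, and the amide is inert.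

Step 5
Reactants: 8 (methylsulfanyl)benzene; 9 3-ethoxycyclopent-2-en-1-one
Product: 12 3-[(phenylsulfanyl)methyl]cyclopent-2-en-1-one, via phenylthiomethyllithium 10 (not isolated), via tertiary alkoxide adduct 11 (not isolated)
Conditions: 8, n-BuLi, DABCO, THF, 0 °C; then 9, −78 °C; then 1 M HCl, rt
Reagents that add atoms: none
Why: Stork–Danheiser sequence: lithiated thioanisole adds 1,2 to the vinylogous ester, and acid hydrolysis with 1,3-carbonyl transposition gives the enone. This places the C12–S unit on the future C13.

Step 6
Reactants: 12 3-[(phenylsulfanyl)methyl]cyclopent-2-en-1-one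
Product: 13 (1S)-3-[(phenylsulfanyl)methyl]cyclopent-2-en-1-ol
Conditions: (R)-2-methyl-CBS-oxazaborolidine (10 mol %), BH3·SMe2, THF, −30 °C; MeOH
Reagents that add atoms: none
Why: Corey–Bakshi–Shibata reduction: the alkenyl flank acts as the large group, so the (R)-catalyst should give the (S)-carbinol. This centre is the source of absolute configuration, since it later sets C13.

Step 7
Reactants: 13 (1S)-3-[(phenylsulfanyl)methyl]cyclopent-2-en-1-ol; 14 3-methylbutanoyl chloride
Product: 15 (1S)-3-[(phenylsulfanyl)methyl]cyclopent-2-en-1-yl 3-methylbutanoate
Conditions: pyridine, DMAP (cat.), CH2Cl2, 0 °C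
Reagents that add atoms: none
Why: Acylation of a secondary allylic alcohol with an acid chloride under nucleophilic catalysis; no stereocentre is touched.

Step 8
Reactants: 15 (1S)-3-[(phenylsulfanyl)methyl]cyclopent-2-en-1-yl 3-methylbutanoate
Product: 18 (2S)-3-methyl-2-[(1S)-1-[(phenylsulfanyl)methyl]cyclopent-2-en-1-yl]butanoic acid, via silyl ketene acetal 16 (not isolated), via trimethylsilyl ester 17 (not isolated)
Conditions: LiN(i-Pr)2, THF, −78 °C; Me3SiCl, Et3N; −78 to 60 °C; then 1 M HCl
Reagents that add atoms: none
Why: Ireland–Claisen rearrangement: kinetic enolisation in THF gives the (E)-silyl ketene acetal 16 (isopropyl cis to the allylic oxygen), and the suprafacial [3,3] shift sets quaternary C13 from the carbinol centre. In a chair transition state the isopropyl group lies in the open sector between C12 and the vinylic C7–H, which gives the (2S) centre C4 (isopropyl anti to C12 in the extended chain). If the ring imposes a boat, the (Z)-ketene acetal (THF–DMPU) leads to the same acid.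

Step 9
Reactants: 18 (2S)-3-methyl-2-[(1S)-1-[(phenylsulfanyl)methyl]cyclopent-2-en-1-yl]butanoic acid
Product: 19 (2S)-3-methyl-2-[(1S)-1-[(phenylsulfanyl)methyl]cyclopent-2-en-1-yl]butan-1-ol
Conditions: LiAlH4, THF, 0 °C to rt
Reagents that add atoms: none
Why: Hydride reduction of the carboxylic acid to the primary alcohol C5–OH; sulfide and alkene are inert.

Step 10
Reactants: 19 (2S)-3-methyl-2-[(1S)-1-[(phenylsulfanyl)methyl]cyclopent-2-en-1-yl]butan-1-ol
Product: 20 (2S)-2-[(1S)-1-(benzenesulfonylmethyl)cyclopent-2-en-1-yl]-3-methylbutan-1-ol
Conditions: H2O2 (30%), (NH4)6Mo7O24 (cat.), EtOH, 0 °C to rt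
Reagents that add atoms: hydrogen peroxide OO
Why: Molybdate-catalysed oxidation of sulfide to sulfone, which leaves the disubstituted alkene alone. It precedes sulfonylation of C5–OH because a sulfide would displace a C5 sulfonate to give a five-membered sulfonium salt.

Step 11
Reactants: 20 (2S)-2-[(1S)-1-(benzenesulfonylmethyl)cyclopent-2-en-1-yl]-3-methylbutan-1-ol
Product: 21 (2S)-2-[(1S)-1-(benzenesulfonylmethyl)cyclopent-2-en-1-yl]-3-methylbutyl 4-methylbenzenesulfonate
Conditions: TsCl, Et3N, DMAP (cat.), CH2Cl2, 0 °C to rt
Reagents that add atoms: 4-methylbenzenesulfonyl chloride Cc1ccc(cc1)S(Cl)(=O)=O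
Why: Sulfonylation of a primary alcohol; the tosylate is the leaving group for the later closure of C5–C6.

Step 12
Reactants: 21 (2S)-2-[(1S)-1-(benzenesulfonylmethyl)cyclopent-2-en-1-yl]-3-methylbutyl 4-methylbenzenesulfonate
Product: 22 (2S)-2-[(1S)-1-(benzenesulfonylmethyl)-4-oxocyclopent-2-en-1-yl]-3-methylbutyl 4-methylbenzenesulfonate
Conditions: CrO3, 3,5-dimethylpyrazole, CH2Cl2, −20 °C
Reagents that add atoms: chromium trioxide O=[Cr](=O)=O
Why: Allylic oxidation by the CrO3–3,5-dimethylpyrazole complex: C15 is the only allylic CH2 (C13 is quaternary), so the 4,4-disubstituted cyclopent-2-enone forms regioselectively. Sulfone and tosylate are stable to the oxidant.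

Step 13
Reactants: 22 (2S)-2-[(1S)-1-(benzenesulfonylmethyl)-4-oxocyclopent-2-en-1-yl]-3-methylbutyl 4-methylbenzenesulfonate
Product: 24 methyl 2-[(1S,2S)-2-(benzenesulfonylmethyl)-2-[(2S)-3-methyl-1-(tosyloxy)butan-2-yl]-4-oxocyclopentyl]acetate, via silyl enol ether 23 (not isolated)
Conditions: CH2=C(OMe)OSi(t-Bu)Me2, t-BuMe2SiOTf (10 mol %), CH2Cl2, −78 °C; then 1 M HCl, THF, rt
Reagents that add atoms: 1-[(tert-butyldimethylsilyl)oxy]-1-methoxyethene COC(=C)O[Si](C)(C)C(C)(C)C
Why: Mukaiyama–Michael addition under silyl triflate catalysis, then hydrolysis of the silyl enol ether 23. The nucleophile should attack C7 anti to the branched C4 chain on C13 (cis to CH2SO2Ph), which puts C8 on the face that becomes syn to the C14–C15 bridge.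

Step 14
Reactants: 24 methyl 2-[(1S,2S)-2-(benzenesulfonylmethyl)-2-[(2S)-3-methyl-1-(tosyloxy)butan-2-yl]-4-oxocyclopentyl]acetate
Product: 25 norbornanone keto ester (C15 ketone; CH2SO2Ph on C13; exo isopropyl on C4; CH2CO2Me on C7 syn to C15)
Conditions: KN(SiMe3)2 (1.0 equiv), THF, −78 to 0 °C
Reagents that add atoms: none
Why: Intramolecular enolate alkylation (5-exo-tet): the two ketone enolates equilibrate through the amine, but only the C6 enolate can reach C5–OTs. The tether fixes bridgehead C6 and leaves the isopropyl group exo; O-alkylation would need a bridgehead enol ether. One equivalent of base keeps the less acidic sulfone and ester positions protonated.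

Step 15
Reactants: 25 norbornanone keto ester
Product: 27 δ-lactone (O15–C(=O)–C8H2 on the norbornane; CH2SO2Ph on C13; exo isopropyl on C4), via exo alkoxide 26 (not isolated)
Conditions: LiBH(s-Bu)3, THF, −78 °C to rt; aq. NH4Cl
Reagents that add atoms: none
Why: Hydride adds to the C15 ketone from the endo face because the exo face is covered by the syn C7 side chain (as in camphor). The exo alkoxide 26 lies within bonding distance of the ester carbonyl and closes the δ-lactone with loss of methoxide. The lactone protects O15, activates C8, and joins the two groups that must share the axial site of ring B after the key step.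

Step 16
Reactants: 27 δ-lactone; 7 (E)-6-chloro-N-methoxy-N,5-dimethylhex-4-enamide
Product: 28 C8-acylated lactone (C8–C21(=O)–C20–C19–C17=C9(CH3)–C11H2Cl with E alkene; C8 epimers)
Conditions: LiN(SiMe3)2 (1.1 equiv), THF, −78 °C; then 7, −78 to −20 °C; aq. NH4Cl
Reagents that add atoms: none
Why: Claisen-type acylation of a lactone lithium enolate by a Weinreb amide: the lactone C8–H is more acidic than the sulfone C12–H, and the tetrahedral chelate persists until work-up. One equivalent of base therefore suffices and the allylic chloride is not attacked at low temperature.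

Step 17
Reactants: 28 C8-acylated lactone
Product: 29 macrocyclic sulfone (ten-membered ring C7–C8–C21(=O)–C20–C19–C17=C9–C11–C12(SO2Ph)–C13; E alkene)
Conditions: LiN(i-Pr)2 (2.3 equiv), THF (0.002 M, slow addition of 28), −78 to 0 °C; aq. NH4Cl
Reagents that add atoms: none
Why: Intramolecular alkylation of a sulfone-stabilised carbanion by an allylic chloride under high dilution, a method used for ten-membered and larger carbocycles with E trisubstituted alkenes. The first equivalent of base stores the β-keto lactone as its unreactive enolate; the second gives the C12 carbanion, which attacks C11 by SN2 and keeps the E alkene. The enolate cannot alkylate at C11, since that would close a seven-membered ring containing an E alkene.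

Step 18
Reactants: 29 macrocyclic sulfone
Product: 30 macrocyclic β-keto lactone (C12H2; key-step precursor)
Conditions: LiN(SiMe3)2 (1.1 equiv), THF, −78 °C; then LiC10H8 (lithium naphthalenide), −78 °C; aq. NH4Cl
Reagents that add atoms: none
Why: Reductive desulfonylation by electron transfer: the β-keto lactone is first converted into its lithium enolate, which resists reduction, and the arenide then cleaves the C12–S bond. The C12 carbanion is protonated by the silylamine.

Step 19
Reactants: 30 macrocyclic β-keto lactone
Product: 31 pentacyclic bromo β-keto lactone (trans-fused rings A and B; C8 carbonyl carbon bonded to O15; equatorial Br on C17)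
Conditions: Et2SBr·SbCl5Br (1.1 equiv), MeNO2, −25 °C, 10 min; aq. Na2SO3, NaHCO3
Reagents that add atoms: bromodiethylsulfonium bromopentachloroantimonate CC[S+](Br)CC.Cl[Sb-](Cl)(Cl)(Cl)(Cl)Br
Why: Proposed new method: Br+ adds to C17 of the E alkene, the developing tertiary cation at C9 is trapped across the ring by C8 of the enol of the β-keto lactone, and the oxocarbenium ion loses a proton; the closest known reaction types are the electrophile-induced transannular cyclisation of (E,E)-cyclodeca-1,5-dienes to trans-decalins and bromonium-initiated polyene cyclisations ended by enol-type carbon nucleophiles. The single new bond C8–C9 divides the ten-membered ring into two six-membered rings, so the ring count rises by one: ring A closes 6-endo-trig with respect to C9=C17 and ring B closes 6-exo-trig. C17 is set by anti addition across the E alkene, which leaves Br equatorial and cis to the C9 methyl. C8 can be reached only on the face turned towards C13, because the lactone holds its carbonyl carbon anti to C7–H; this is the one chair of ring B that the norbornane permits, with the carbonyl carbon axial where C8–H of the target will stand. C9 is set by the chair of ring A: with the E alkene and the enol in its extended form (C20 trans to C7) the ring fusion is trans and the methyl is axial on the face of C7–H. The selectivities needed are C- over O-capture and the trans- over the cis-fused mode. O-capture would give a bridgehead enol ether in a bicyclo[5.3.1] system, and the cis mode would put C7 axial on ring A and C17 axial on ring B, but neither is excluded outright.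

Step 20
Reactants: 31 pentacyclic bromo β-keto lactone
Product: 33 bromo keto alcohol (C8–H trans to the C9 methyl; exo C15–OH; C21 ketone), via hydroxy keto acid 32 (not isolated)
Conditions: LiOH, THF–H2O (3:1), 0 °C to rt; then 1 M HCl to pH 2, 40 °C
Reagents that add atoms: none
Why: Saponification by acyl–oxygen cleavage: the strained δ-lactone is the more electrophilic carbonyl and its tetrahedral adduct expels an alkoxide, a far better leaving group than the lactone enolate that retro-Claisen cleavage of C8–C21 would have to release, and the carboxylate formed closes that path. Acidification and gentle warming then decarboxylate the β-keto acid 32 through its enol and leave O15–H free. Ketonisation places C8–H on the face of O15 (trans ring fusion), since the epimer would push C21 axially against the C14–C15 bridge.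

Step 21
Reactants: 33 bromo keto alcohol
Product: 34 target bromo diol
Conditions: CeCl3 (anhydrous), MeMgBr (3 equiv), THF, −78 °C; aq. NH4Cl
Reagents that add atoms: methylmagnesium bromide C[Mg]Br
Why: Organocerium addition to the hindered, enolisable C21 ketone: the axial face is blocked by the 1,3-related axial C9 methyl, so methyl enters equatorially and gives the axial hydroxyl and equatorial methyl of the target. The low basicity of the cerium reagent avoids enolisation towards C20, which could displace the C17 bromide; the free C15 hydroxyl only consumes one equivalent.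

## Compound list

1 | 2-methylbut-3-en-2-ol | CC(C)(O)C=C | starting material
2 | triethyl orthoacetate | CCOC(C)(OCC)OCC | starting material
3 | 1-ethoxy-1-[(2-methylbut-3-en-2-yl)oxy]ethene (mixed ketene acetal) | C=C(OCC)OC(C)(C)C=C | intermediate
4 | ethyl 5-methylhex-4-enoate | CCOC(=O)CCC=C(C)C | intermediate
5 | ethyl (E)-6-hydroxy-5-methylhex-4-enoate | CCOC(=O)CC/C=C(\C)CO | intermediate
6 | (E)-6-hydroxy-N-methoxy-N,5-dimethylhex-4-enamide | CON(C)C(=O)CC/C=C(\C)CO | intermediate
7 | (E)-6-chloro-N-methoxy-N,5-dimethylhex-4-enamide | CON(C)C(=O)CC/C=C(\C)CCl | intermediate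
8 | (methylsulfanyl)benzene (thioanisole) | CSc1ccccc1 | starting material
9 | 3-ethoxycyclopent-2-en-1-one | CCOC1=CC(=O)CC1 | starting material
10 | [(phenylsulfanyl)methyl]lithium | [Li]CSc1ccccc1 | intermediate
11 | 3-ethoxy-1-[(phenylsulfanyl)methyl]cyclopent-2-en-1-ol (racemic; lithium alkoxide in the flask) | CCOC1=CC(O)(CSc2ccccc2)CC1 | intermediate
12 | 3-[(phenylsulfanyl)methyl]cyclopent-2-en-1-one | O=C1C=C(CSc2ccccc2)CC1 | intermediate
13 | (1S)-3-[(phenylsulfanyl)methyl]cyclopent-2-en-1-ol | O[C@@H]1C=C(CSc2ccccc2)CC1 | intermediate
14 | 3-methylbutanoyl chloride | CC(C)CC(Cl)=O | starting material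
15 | (1S)-3-[(phenylsulfanyl)methyl]cyclopent-2-en-1-yl 3-methylbutanoate | CC(C)CC(=O)O[C@@H]1C=C(CSc2ccccc2)CC1 | intermediate
16 | (E)-trimethylsilyl ketene acetal of 15 (isopropyl cis to the ring oxygen) | CC(C)/C=C(/O[Si](C)(C)C)O[C@@H]1C=C(CSc2ccccc2)CC1 | intermediate
17 | trimethylsilyl ester of 18 | CC(C)[C@H](C(=O)O[Si](C)(C)C)[C@@]1(CSc2ccccc2)C=CCC1 | intermediate
18 | (2S)-3-methyl-2-[(1S)-1-[(phenylsulfanyl)methyl]cyclopent-2-en-1-yl]butanoic acid | CC(C)[C@H](C(=O)O)[C@@]1(CSc2ccccc2)C=CCC1 | intermediate
19 | (2S)-3-methyl-2-[(1S)-1-[(phenylsulfanyl)methyl]cyclopent-2-en-1-yl]butan-1-ol | CC(C)[C@H](CO)[C@@]1(CSc2ccccc2)C=CCC1 | intermediate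
20 | (2S)-2-[(1S)-1-(benzenesulfonylmethyl)cyclopent-2-en-1-yl]-3-methylbutan-1-ol | CC(C)[C@H](CO)[C@@]1(CS(=O)(=O)c2ccccc2)C=CCC1 | intermediate
21 | (2S)-2-[(1S)-1-(benzenesulfonylmethyl)cyclopent-2-en-1-yl]-3-methylbutyl 4-methylbenzenesulfonate | CC(C)[C@H](COS(=O)(=O)c2ccc(C)cc2)[C@@]1(CS(=O)(=O)c3ccccc3)C=CCC1 | intermediate
22 | (2S)-2-[(1S)-1-(benzenesulfonylmethyl)-4-oxocyclopent-2-en-1-yl]-3-methylbutyl 4-methylbenzenesulfonate | CC(C)[C@H](COS(=O)(=O)c2ccc(C)cc2)[C@@]1(CS(=O)(=O)c3ccccc3)C=CC(=O)C1 | intermediate
23 | tert-butyldimethylsilyl enol ether of 24 (C6=C15–OSi) | CC(C)[C@H](COS(=O)(=O)c2ccc(C)cc2)[C@@]1(CS(=O)(=O)c3ccccc3)[C@H](CC(=O)OC)C=C(O[Si](C)(C)C(C)(C)C)C1 | intermediate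
24 | methyl 2-[(1S,2S)-2-(benzenesulfonylmethyl)-2-[(2S)-3-methyl-1-(tosyloxy)butan-2-yl]-4-oxocyclopentyl]acetate | CC(C)[C@H](COS(=O)(=O)c2ccc(C)cc2)[C@@]1(CS(=O)(=O)c3ccccc3)[C@H](CC(=O)OC)CC(=O)C1 | intermediate
25 | norbornanone keto ester: C15 ketone, CH2SO2Ph on bridgehead C13, exo isopropyl on C4, CH2CO2Me on C7 syn to the C14–C15 bridge | CC(C)[C@@H]1C[C@@H]2[C@@H](CC(=O)OC)[C@@]1(CS(=O)(=O)c3ccccc3)CC2=O | intermediate
26 | exo C15 alcohol of 25 (lithium alkoxide in the flask) | CC(C)[C@@H]1C[C@@H]2[C@@H](CC(=O)OC)[C@@]1(CS(=O)(=O)c3ccccc3)C[C@H]2O | intermediate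
27 | δ-lactone: O15–C(=O)–C8H2–C7 six-membered ring on the norbornane, CH2SO2Ph on C13, exo isopropyl on C4 | CC(C)[C@@H]1C[C@@H]2[C@H]3CC(=O)O[C@@H]2C[C@@]13CS(=O)(=O)c4ccccc4 | intermediate
28 | 27 acylated at C8 by the (E)-6-chloro-5-methylhex-4-enoyl group (C8 epimers, enolisable) | CC(C)[C@@H]1C[C@@H]2[C@H]3C(C(=O)CC/C=C(\C)CCl)C(=O)O[C@@H]2C[C@@]13CS(=O)(=O)c4ccccc4 | intermediate
29 | macrocyclic β-keto lactone sulfone: ten-membered ring C7–C8–C21(=O)–C20–C19–C17=C9(CH3)–C11–C12(SO2Ph)–C13, E alkene | CC(C)[C@@H]1C[C@@H]2[C@H]3C4C(=O)O[C@@H]2C[C@@]13C(S(=O)(=O)c5ccccc5)C/C(C)=C/CCC4=O | intermediate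
30 | macrocyclic β-keto lactone with C12H2 (key-step precursor) | CC(C)[C@@H]1C[C@@H]2[C@H]3C4C(=O)O[C@@H]2C[C@@]13CC/C(C)=C/CCC4=O | intermediate
31 | pentacyclic bromo β-keto lactone: trans-fused rings A and B, C8 carbonyl carbon bonded to O15, axial C9 methyl, equatorial C17 bromide, C21 ketone | CC(C)[C@@H]1C[C@@H]2[C@H]3[C@@]4(C5=O)[C@](C)(CC[C@@]31C[C@H]2O5)[C@@H](Br)CCC4=O | intermediate
32 | opened lactone: C8 carboxylic acid, exo C15–OH, C21 ketone | CC(C)[C@@H]1C[C@@H]2[C@H]3[C@@]4(C(=O)O)[C@](C)(CC[C@@]31C[C@H]2O)[C@@H](Br)CCC4=O | intermediate
33 | bromo keto alcohol: C8–H trans to the C9 methyl, exo C15–OH, C21 ketone | CC(C)[C@@H]1C[C@@H]2[C@H]3[C@H]4[C@](C)(CC[C@@]31C[C@H]2O)[C@@H](Br)CCC4=O | intermediate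
34 | target bromo diol (CNP0317598.2) | CC(C)[C@@H]1C[C@@H]2[C@H]3[C@H]4[C@](C)(CC[C@@]31C[C@H]2O)[C@@H](Br)CC[C@@]4(C)O | target

## Step count and least certain steps

Total: 21 steps. Longest linear sequence: 17 steps (steps 5 to 21, from 9). The side chain 7 takes 4 steps (1 to 4) and joins at step 16.

**Step 19 (key step).** The most likely failure is bromination of the enol carbon C8, or collapse of the bromonium ion by bromide capture or proton loss before the ring-spanning carbon attacks, because the β-keto lactone is mostly ketonic. Closure through the cis-fused mode (wrong face of C9) is the second concern.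
Fallback with known chemistry, from 30 back to 31: mercury-initiated cyclisation with Hg(OTf)2 and PhNMe2 in MeNO2 at −20 °C, quenched with aqueous NaBr, should give the C17 organomercury bromide F1, with mercury equatorial by the same anti addition. Divalent mercury adds reversibly to the alkene and cannot halogenate C8, which gives the carbon nucleophile time to close the ring. Br2 with LiBr in pyridine in the dark then replaces mercury by bromine with retention and returns to 31.

**Step 17 (macrocyclisation).** The most likely failure is oligomerisation by intermolecular alkylation, or loss of HCl from the allylic chloride, because the C12 carbanion is neopentyl-like and the ten-membered transition state is strained.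
Fallback, from 27 back to 29: the hindered C11–C12 bond is made intermolecularly and the ring is closed at C19–C20 instead. The dianion of 27 (LiN(i-Pr)2, 2.1 equiv) is alkylated at C12, its more basic site, by the known tert-butyl{[(2E)-4-chloro-3-methylbut-2-en-1-yl]oxy}dimethylsilane F2, which gives the silyl ether F3. Bu4NF buffered with AcOH then frees the allylic alcohol F4, and PPh3 with hexachloroacetone converts it into the allylic chloride F5. Acetylation of C8 (LiN(SiMe3)2, then N-methoxy-N-methylacetamide) gives the acetyl lactone F6. The dianion of its β-keto lactone unit (NaH, then n-BuLi) is alkylated through the terminal carbon C20 by C19–Cl under high dilution, which gives 29.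

**Step 20 (lactone opening and decarboxylation).** The most likely failure is cleavage of the C8–C21 bond by hydroxide (retro-Claisen), since C8 is quaternary and the keto lactone cannot be stored as an enolate, or base-induced displacement of the γ-bromide through the C20 enolate.
Fallback, from 31 back to the route at 34: the ketone is removed before hydroxide is used. NaBH4 in MeOH should reduce the C21 ketone from the equatorial side to the carbinol lactone F7, whose axial alkoxide is cis to the bromide and cannot displace it. LiOH then opens the lactone to the dihydroxy acid F8. Dess–Martin periodinane oxidises both secondary alcohols, and the β-keto acid decarboxylates on warming to the diketone F9. MeMgBr–CeCl3 at −78 °C should add to the cyclohexanone C21 in preference to the camphor-like C15 ketone, giving the keto carbinol F10. NaBH4 finally reduces C15 from the endo face to give 34.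

**Step 8 (Ireland–Claisen).** The most likely failure is loss of diastereocontrol at C4, because a cyclopentenyl ester can rearrange through a boat as well as a chair and the ketene acetal geometry can erode.
Fallback, from 13 and 2 back to 18: C4 is set on a rigid bicycle instead. Johnson–Claisen rearrangement of 13 with 2 gives the ethyl ester F11, in which C13 is set by the same chirality transfer and C4 is still CH2. LiOH gives the acid F12, and I2 with NaHCO3 closes the cis-fused iodolactone F13. Its lithium enolate (LiN(SiMe3)2) is alkylated by 2-iodopropane in THF–DMPU on the convex face, cis to C12, which is the required configuration and gives the isopropyl iodolactone F14. Zn in AcOH then restores the C6=C7 alkene and the acid 18.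

**Step 6 (CBS reduction).** The most likely failure is insufficient enantioselectivity, since the two flanks of the carbonyl group (CH= and CH2) differ little in size.
Fallback, from 12 back to 13: reduction with NaBH4 and CeCl3 in MeOH gives the racemic alcohol F15. Kinetic resolution with Candida antarctica lipase B and vinyl acetate should acetylate the (R)-enantiomer to the acetate F16 and leave (S)-13, which is separated from it.

## Further compounds

F1 | step 19 | C17 bromomercurio analogue of 31 | CC(C)[C@@H]1C[C@@H]2[C@H]3[C@@]4(C5=O)[C@](C)(CC[C@@]31C[C@H]2O5)[C@@H]([Hg]Br)CCC4=O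
F2 | step 17 | tert-butyl{[(2E)-4-chloro-3-methylbut-2-en-1-yl]oxy}dimethylsilane | ClC/C(C)=C/CO[Si](C)(C)C(C)(C)C
F3 | step 17 | 27 alkylated at C12 by the C11–C19 unit, C19 silyl ether | CC(C)[C@@H]1C[C@@H]2[C@H]3CC(=O)O[C@@H]2C[C@@]13C(S(=O)(=O)c4ccccc4)C/C(C)=C/CO[Si](C)(C)C(C)(C)C
F4 | step 17 | C19 allylic alcohol from F3 | CC(C)[C@@H]1C[C@@H]2[C@H]3CC(=O)O[C@@H]2C[C@@]13C(S(=O)(=O)c4ccccc4)C/C(C)=C/CO
F5 | step 17 | C19 allylic chloride from F4 | CC(C)[C@@H]1C[C@@H]2[C@H]3CC(=O)O[C@@H]2C[C@@]13C(S(=O)(=O)c4ccccc4)C/C(C)=C/CCl
F6 | step 17 | C8-acetyl lactone from F5 | CC(C)[C@@H]1C[C@@H]2[C@H]3C(C(C)=O)C(=O)O[C@@H]2C[C@@]13C(S(=O)(=O)c4ccccc4)C/C(C)=C/CCl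
F7 | step 20 | C21 axial carbinol of 31 (lactone intact) | CC(C)[C@@H]1C[C@@H]2[C@H]3[C@@]4(C5=O)[C@](C)(CC[C@@]31C[C@H]2O5)[C@@H](Br)CC[C@H]4O
F8 | step 20 | dihydroxy acid from F7 | CC(C)[C@@H]1C[C@@H]2[C@H]3[C@@]4(C(=O)O)[C@](C)(CC[C@@]31C[C@H]2O)[C@@H](Br)CC[C@H]4O
F9 | step 20 | C15,C21 diketone with C8–H trans | CC(C)[C@@H]1C[C@@H]2[C@H]3[C@H]4[C@](C)(CC[C@@]31CC2=O)[C@@H](Br)CCC4=O
F10 | step 20 | C15 ketone with the C21 tertiary carbinol | CC(C)[C@@H]1C[C@@H]2[C@H]3[C@H]4[C@](C)(CC[C@@]31CC2=O)[C@@H](Br)CC[C@@]4(C)O
F11 | step 8 | ethyl 2-[(1R)-1-[(phenylsulfanyl)methyl]cyclopent-2-en-1-yl]acetate | CCOC(=O)C[C@@]1(CSc2ccccc2)C=CCC1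
F12 | step 8 | 2-[(1R)-1-[(phenylsulfanyl)methyl]cyclopent-2-en-1-yl]acetic acid | OC(=O)C[C@@]1(CSc2ccccc2)C=CCC1
F13 | step 8 | cis-fused iodolactone of F12 (O on C7, iodine on C6 trans to O) | O=C1C[C@]2(CSc3ccccc3)CC[C@@H](I)[C@@H]2O1
F14 | step 8 | F13 with isopropyl on C4, convex face | CC(C)[C@@H]1C(=O)O[C@H]2[C@H](I)CC[C@@]12CSc3ccccc3
F15 | step 6 | racemic 3-[(phenylsulfanyl)methyl]cyclopent-2-en-1-ol | OC1C=C(CSc2ccccc2)CC1
F16 | step 6 | (1R)-3-[(phenylsulfanyl)methyl]cyclopent-2-en-1-yl acetate | CC(=O)O[C@H]1C=C(CSc2ccccc2)CC1
A1 | alternative 1 | enyne precursor of the Pauson–Khand step | CC(C)[C@H](CO[Si](C)(C)C(C)(C)C)C(=C)CC[C@]1(C)[C@@H](Br)CCC2(OCCO2)[C@H]1C#C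
A2 | alternative 1 | tricyclic cyclopentenone with quaternary C13 | CC(C)[C@H](CO[Si](C)(C)C(C)(C)C)[C@]12CC(=O)C=C1[C@@H]1C3(OCCO3)CC[C@H](Br)[C@@]1(C)CC2
A3 | alternative 2 | C15 phenylselenoester with C7 vinyl and C13 2-methylprop-1-enyl groups | CC(C)=C[C@@]1(CC(=O)[Se]c2ccccc2)CC[C@]3(C)C4(OCCO4)CC[C@@](C)(O)[C@H]3[C@@H]1C=C
A4 | alternative 2 | tetracyclic C15 ketone with C17 ketal | CC(C)[C@@H]1C[C@@H]2[C@H]3[C@H]4[C@](C)(CC[C@@]31CC2=O)C5(OCCO5)CC[C@@]4(C)O
A5 | alternative 3 | cyclopentene C5 tosylate with rings A and B | CC(C)[C@H](COS(=O)(=O)c1ccc(C)cc1)[C@]12CC=C[C@H]1[C@@H]3C(=O)CC[C@H](Br)[C@@]3(C)CC2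
A6 | alternative 3 | tetracyclic exo formate ketone | CC(C)[C@@H]1C[C@@H]2[C@H]3[C@H]4[C@](C)(CC[C@@]31C[C@H]2OC=O)[C@@H](Br)CCC4=O
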